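## Retrosynthetic overview

1. Target 16 ⇒ acylfilicinic acid (R)-8 + acylphloroglucinol 12 + one-carbon aminal 13; the methylene bridge is made last by Mannich reaction, elimination and Michael addition.
2. (R)-8 ⇒ iodo ether 7 (zinc reopening of a β-iodo ether) ⇒ 4 + butanoic acid 5 (C-acylation of the only free 1,3-dione carbon).
3. Key disconnection: the ether C–O bond of 4. Enantioselective iodoetherification of the prochiral trione 3 picks one of two enantiotopic enol oxygens and so fixes the quaternary carbon.
4. 3 ⇒ 2-methylphloroglucinol 1 + prenyl bromide 2 (alkylative dearomatization); 12 ⇒ 5-methoxyresorcinol 9 + hexanenitrile 10 (Hoesch acylation).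
5. Ring order: the cyclohexadienone ring comes from dearomatization of bought 1 (step 1); a temporary dihydropyran ring is closed in step 2 and reopened in step 4; the aromatic ring is bought as 9.

Assumption: the sense of induction of the cinchona catalyst in step 2 cannot be predicted with certainty; whichever pseudoenantiomer is found to give the (3S,4aS) ether 4 is taken.

## Route

Step 1
Reactants: 1 2-methylbenzene-1,3,5-triol (2-methylphloroglucinol), 2 1-bromo-3-methylbut-2-ene (prenyl bromide)
Product: 3 3,5-dihydroxy-4-methyl-4-(3-methylbut-2-en-1-yl)cyclohexa-2,5-dien-1-one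
Conditions: 1 (2 equiv), NaOMe (1 equiv), MeOH, −20 to 0 °C; extraction into aq. NaHCO3, then HCl to pH 3 at 0 °C
Reagents that add atoms: none
Why: Alkylative dearomatization (C-alkylation of the phloroglucinol anion at the methyl-bearing carbon) gives the vinylogous diacid 3, which is the only product acidic enough to be extracted by NaHCO3; C4 is prochiral, so no stereocenter is formed yet.

Step 2
Reactants: 3 3,5-dihydroxy-4-methyl-4-(3-methylbut-2-en-1-yl)cyclohexa-2,5-dien-1-one
Product: 4 (3S,4aS)-5-hydroxy-3-iodo-2,2,4a-trimethyl-2,3,4,4a-tetrahydro-7H-chromen-7-one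
Conditions: N-iodosuccinimide (1.05 equiv), (DHQD)2PHAL or (DHQ)2PHAL (10 mol%, the one that furnishes the (3S,4aS) ether), CHCl3/toluene 1:1, −40 °C, dark; aq. Na2S2O3
Reagents that add atoms: N-iodosuccinimide, O=C1CCC(=O)N1I
Why: Proposed new method: a catalyst-controlled desymmetrizing 6-endo iodoetherification (a vinylogous iodolactonization) in which the acidic enol of 3 (pKa about 4 to 5) ion-pairs with a quinuclidine nitrogen of the catalyst, electrophilic iodine is delivered to the prenyl alkene and the tertiary carbon is captured (Markovnikov) by one of the two enantiotopic enol oxygens through a chair transition state (iodine equatorial, the C4a methyl forced axial by the ring fusion), so that this C–O bond formation alone sets the quaternary centre as 4aS; iodination at the free enol carbons is expected to be reversible because 2-iodo-1,3-diones hand their iodine back to the amine catalyst, whereas ether formation is not; the closest known reaction type is the cinchona-alkaloid-catalysed enantioselective halolactonization and haloetherification of alkenoic acids and alkenols, not yet shown for enolized cyclic triones or for setting an all-carbon quaternary centre by choice between two enol oxygens.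

Step 3
Reactants: 4 (3S,4aS)-5-hydroxy-3-iodo-2,2,4a-trimethyl-2,3,4,4a-tetrahydro-7H-chromen-7-one, 5 butanoic acid
Product: 7 (3S,4aS)-6-butanoyl-5-hydroxy-3-iodo-2,2,4a-trimethyl-2,3,4,4a-tetrahydro-7H-chromen-7-one, via enol ester 6 (not isolated)
Conditions: DCC (1.2 equiv), DMAP (1.0 equiv), CH2Cl2, 0 °C to rt, 16 h
Reagents that add atoms: none
Why: Steglich O-acylation of the free vinylogous acid followed by DMAP-mediated O-to-C acyl shift (the usual one-pot C-acylation of cyclic 1,3-diones) places the butanoyl group on C6, the only carbon between two carbonyls, while C8 is locked in the enol ether and the hindered secondary iodide is inert; both stereocentres are untouched.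

Step 4
Reactants: 7 (3S,4aS)-6-butanoyl-5-hydroxy-3-iodo-2,2,4a-trimethyl-2,3,4,4a-tetrahydro-7H-chromen-7-one
Product: 8 (4R)-2-butanoyl-3,5-dihydroxy-4-methyl-4-(3-methylbut-2-en-1-yl)cyclohexa-2,5-dien-1-one
Conditions: Zn dust (5 equiv), AcOH (3 equiv), THF, 0 °C to rt, 1 h
Reagents that add atoms: none
Why: Reductive β-elimination of the β-iodo ether by zerovalent zinc (the reverse of the iodoetherification, as in the reopening of iodolactones) regenerates the prenyl double bond regiospecifically and frees the enol; the quaternary carbon is not involved, and its descriptor becomes R only because the CIP priorities change.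

Step 5
Reactants: 9 5-methoxybenzene-1,3-diol (5-methoxyresorcinol), 10 hexanenitrile
Product: 12 1-(2,4-dihydroxy-6-methoxyphenyl)hexan-1-one, via ketiminium chloride 11 (not isolated)
Conditions: ZnCl2 (0.5 equiv), HCl gas, Et2O, 0 °C, 24 h; then H2O, 100 °C, 1 h
Reagents that add atoms: water, O
Why: Houben–Hoesch acylation at C4 (two equivalent sites, para to a free hydroxyl) gives the 2,4-dihydroxy-6-methoxy ketone as the main isomer, separable by chromatography from the symmetric 2,6-dihydroxy-4-methoxy isomer, under conditions that do not cleave the methyl ether.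

Step 6
Reactants: 8 (4R)-2-butanoyl-3,5-dihydroxy-4-methyl-4-(3-methylbut-2-en-1-yl)cyclohexa-2,5-dien-1-one, 12 1-(2,4-dihydroxy-6-methoxyphenyl)hexan-1-one, 13 N,N,N',N'-tetramethylmethanediamine
Product: 16 (4R)-2-butanoyl-6-[(3-hexanoyl-2,6-dihydroxy-4-methoxyphenyl)methyl]-3,5-dihydroxy-4-methyl-4-(3-methylbut-2-en-1-yl)cyclohexa-2,5-dien-1-one, via Mannich base 14 (not isolated), via methylene trione 15 (not isolated)
Conditions: 13 (1.0 equiv), MeCN, 0 °C to rt, 1 h; then 12 (2.0 equiv), 50 °C, 6 h; cold 1 M HCl wash
Reagents that add atoms: none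
Why: Mannich aminomethylation of the only free enol carbon of 8, elimination of dimethylamine to the 2-methylidene-1,3-dione and Friedel–Crafts-type Michael addition of phenol 12 through C3 (between its two hydroxyls) build the methylene bridge in the standard way for joining filicinic acid and acylphloroglucinol units; converting all of 8 to 14 before 12 is added suppresses homodimers, and the quaternary centre is untouched.

## Compound list

1 | 2-methylbenzene-1,3,5-triol | Cc1c(O)cc(O)cc1O | starting material
2 | 1-bromo-3-methylbut-2-ene | CC(C)=CCBr | starting material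
3 | 3,5-dihydroxy-4-methyl-4-(3-methylbut-2-en-1-yl)cyclohexa-2,5-dien-1-one | CC(C)=CCC1(C)C(O)=CC(=O)C=C1O | intermediate
4 | (3S,4aS)-5-hydroxy-3-iodo-2,2,4a-trimethyl-2,3,4,4a-tetrahydro-7H-chromen-7-one | CC1(C)OC2=CC(=O)C=C(O)[C@]2(C)C[C@@H]1I | intermediate
5 | butanoic acid | CCCC(=O)O | starting material
6 | (3S,4aR)-3-iodo-2,2,4a-trimethyl-5-oxo-3,4,4a,5-tetrahydro-2H-chromen-7-yl butanoate | CC1(C)OC2=CC(OC(=O)CCC)=CC(=O)[C@]2(C)C[C@@H]1I | intermediate
7 | (3S,4aS)-6-butanoyl-5-hydroxy-3-iodo-2,2,4a-trimethyl-2,3,4,4a-tetrahydro-7H-chromen-7-one | CC1(C)OC2=CC(=O)C(C(=O)CCC)=C(O)[C@]2(C)C[C@@H]1I | intermediate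
8 | (4R)-2-butanoyl-3,5-dihydroxy-4-methyl-4-(3-methylbut-2-en-1-yl)cyclohexa-2,5-dien-1-one | O=C1C=C(O)[C@@](C)(CC=C(C)C)C(O)=C1C(=O)CCC | intermediate
9 | 5-methoxybenzene-1,3-diol | COc1cc(O)cc(O)c1 | starting material
10 | hexanenitrile | CCCCCC#N | starting material
11 | 1-(2,4-dihydroxy-6-methoxyphenyl)hexan-1-iminium chloride | CCCCCC(=[NH2+])c1c(O)cc(O)cc1OC.[Cl-] | intermediate
12 | 1-(2,4-dihydroxy-6-methoxyphenyl)hexan-1-one | CCCCCC(=O)c1c(O)cc(O)cc1OC | intermediate
13 | N,N,N',N'-tetramethylmethanediamine | CN(C)CN(C)C | starting material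
14 | (4R)-2-butanoyl-6-[(dimethylamino)methyl]-3,5-dihydroxy-4-methyl-4-(3-methylbut-2-en-1-yl)cyclohexa-2,5-dien-1-one | CN(C)CC1=C(O)[C@@](C)(CC=C(C)C)C(O)=C(C(=O)CCC)C1=O | intermediate
15 | (4S)-2-butanoyl-3-hydroxy-4-methyl-4-(3-methylbut-2-en-1-yl)-6-methylidenecyclohex-2-ene-1,5-dione | C=C1C(=O)C(C(=O)CCC)=C(O)[C@](C)(CC=C(C)C)C1=O | intermediate
16 | (4R)-2-butanoyl-6-[(3-hexanoyl-2,6-dihydroxy-4-methoxyphenyl)methyl]-3,5-dihydroxy-4-methyl-4-(3-methylbut-2-en-1-yl)cyclohexa-2,5-dien-1-one | CCCCCC(=O)c1c(OC)cc(O)c(CC2=C(O)[C@@](C)(CC=C(C)C)C(O)=C(C(=O)CCC)C2=O)c1O | target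

## Step count and risks

Total steps: 6. Longest linear sequence: 5 (steps 1, 2, 3, 4, 6); step 5 is a one-step side branch.

The three steps most likely to fail:

**Step 1 (site selectivity).** Prenylation of 1 can also occur at the two unsubstituted ring carbons (giving aromatic 4-prenyl products) and a second time on 3, so 3 is expected in only about 30% yield. Fallback, blocking both free ring carbons first: setting out from 1, double Vilsmeier–Haack formylation (POCl3, DMF, then water) gives 2,4,6-trihydroxy-5-methylbenzene-1,3-dicarbaldehyde F1. With NaOMe in MeOH, 2 can then alkylate only the methyl-bearing carbon and gives 2,6-diformyl-3,5-dihydroxy-4-methyl-4-(3-methylbut-2-en-1-yl)cyclohexa-2,5-dien-1-one F2. Both formyl groups are then removed by retro-Claisen cleavage in aqueous NaOH at 50 °C, which comes back to the route at 3.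

**Step 2 (the proposed new step).** Three things can go wrong: iodine may stay on the free enol carbons instead of being passed on to the alkene, a racemic uncatalysed cyclization may compete, and the catalyst may discriminate poorly between the two enol oxygens. Only the C4a configuration matters: the iodide-bearing carbon is destroyed in step 4, and a 5-exo ether would reopen to the same constitution, so the enantiomer ratio is read on 8 by chiral HPLC. Fallback with known chemistry: setting out from 3, C-acylation with one equivalent of 5 (DCC, DMAP, CH2Cl2) gives racemic 2-butanoyl-3,5-dihydroxy-4-methyl-4-(3-methylbut-2-en-1-yl)cyclohexa-2,5-dien-1-one F3. This is resolved by preparative chiral SFC on an amylose tris(3,5-dimethylphenylcarbamate) phase; (4S)-2-butanoyl-3,5-dihydroxy-4-methyl-4-(3-methylbut-2-en-1-yl)cyclohexa-2,5-dien-1-one F4 is discarded, and the (4R)-enantiomer is 8, where the route is rejoined.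

**Step 6 (regiochemistry on 12, cross- versus homo-coupling).** Attack of 12 through C5 instead of C3, or scrambling of the methylene bridge, would give isomers or homodimers. Fallback with reversed polarity and the regiochemistry fixed beforehand: setting out from 12, Mannich reaction with aqueous dimethylamine and formaldehyde in EtOH gives 1-[3-[(dimethylamino)methyl]-2,4-dihydroxy-6-methoxyphenyl]hexan-1-one F5, which is purified and its substitution pattern proven by HMBC. Heating F5 with 8 in dioxane at 80 °C releases the ortho-quinone methide of the aromatic unit, which is captured by C6 of 8 and comes back to the route at 16.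

## Further compounds

F1 | step 1 | 2,4,6-trihydroxy-5-methylbenzene-1,3-dicarbaldehyde | Cc1c(O)c(C=O)c(O)c(C=O)c1O
F2 | step 1 | 2,6-diformyl-3,5-dihydroxy-4-methyl-4-(3-methylbut-2-en-1-yl)cyclohexa-2,5-dien-1-one | O=CC1=C(O)C(C)(CC=C(C)C)C(O)=C(C=O)C1=O
F3 | step 2 | racemic 2-butanoyl-3,5-dihydroxy-4-methyl-4-(3-methylbut-2-en-1-yl)cyclohexa-2,5-dien-1-one | O=C1C=C(O)C(C)(CC=C(C)C)C(O)=C1C(=O)CCC
F4 | step 2 | (4S)-2-butanoyl-3,5-dihydroxy-4-methyl-4-(3-methylbut-2-en-1-yl)cyclohexa-2,5-dien-1-one | O=C1C=C(O)[C@](C)(CC=C(C)C)C(O)=C1C(=O)CCC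
F5 | step 6 | 1-[3-[(dimethylamino)methyl]-2,4-dihydroxy-6-methoxyphenyl]hexan-1-one | CCCCCC(=O)c1c(OC)cc(O)c(CN(C)C)c1O
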